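Friday's flask is read at 15 d and Tuesday's at 20 d. Both hold the same charge, so the two answers are one curve read twice, and the second follows from the first through the fraction of Q left between the readings.

| flask | J | G | remark | time |
|---|---|---|---|---|
| birch | 42 mM | 0.67 equiv | run made earlier |  |
| maple | 42 mM | 1.5 equiv | run made earlier |  |
| elm | 21 mM | 1 equiv | run made earlier |  |
| Tuesday's | 42 mM | 1.00 equiv |  | 20 d |
| Friday's | 42 mM | 1.00 equiv |  | 15 d |

| run | time / d | Q / % |
|---|---|---|
| birch | 0.625 | 11.4 |
| birch | 1.67 | 32.5 |
| birch | 3.00 | 44.7 |
| birch | 5.00 | 48.4 |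
| birch | 8.00 | 47.1 |
| birch | 10.0 | 44.3 |
| birch | 12.0 | 43.0 |
| maple | 0.625 | 16.9 |
| maple | 1.67 | 44.1 |
| maple | 3.00 | 63.6 |
| maple | 5.00 | 77.0 |
| maple | 8.00 | 83.0 |
| maple | 10.0 | 82.9 |
| maple | 12.0 | 81.2 |
| elm | 1.04 | 21.4 |
| elm | 1.67 | 33.4 |
| elm | 3.00 | 49.8 |
| elm | 6.00 | 59.7 |
| elm | 12.0 | 54.9 |

(readings scatter by 0.3 percentage points)

- a species is counted by the J in it: one Z counts as two
- the analysis behind the earlier runs scatters by 0.3 percentage points, standard deviation
- steps thought possible: J -> X; G -> E; X + E <-> Q; 2 X -> Z

- which of the two there is more of at the end, counted by the J in each, Tuesday's (Q / Z)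
- which of the two there is more of at the end, counted by the J in each, Friday's (Q / Z)
- how much Q is there at the end, in percent of the J charged: Tuesday's
- how much Q is there at the end, in percent of the J charged: Friday's

The runs give a ladder of times. On the first rung the readings show, Q in the maple run reaches half of its highest reading by 1.67 d. If J goes at that pace, Friday's flask keeps 0.198% of its J at 15 d, so by this estimate hardly any J remains by then, because 1.67 d is shorter than 15 d.

On the next rung, the highest reading of Q stands at 5.00 d in the birch run, 6.00 d in the elm run and 8.00 d in the maple run.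

The last rung is the decline past the highest reading. Its measure is the leak rate, the logarithm of the ratio of an earlier to a later reading of Q, divided by the days between them, an apparent first-order constant. At the same J and over the same days, the birch run reads 0.0228 /d and the maple run, with more G, 0.00548 /d. The elm run has the right equivalents, though half the J:

leak rate = ln(59.7% / 54.9%) / 6.00 d = 0.0140 /d

fraction left over 5.00 d = 0.933

The forecast expects 60% (56% to 64%) for Friday's and 56.5% (52% to 61%) for Tuesday's, with Q and Q ahead: “After the peak Q leaks away through reversal, with X going irreversibly to Z.” The reckoning here borrows its Friday level, and the fraction left carries that to 56.0%, a little less than the forecast's Tuesday figure.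

    J → X (k = 0.0180 /h)
    G → E (k = 0.100 /h)
    X + E ⇌ Q (K = 990 /M, k = 8.00 /M/h)
    2 X → Z (k = 5.60 /M/h)

In Friday's flask G went to E with a half-life of 0.29 d and J to X with one of 1.6 d, each by that step alone, and at 7.50 d J stood at 3.92%, Q at 66.7% and Z at 24.7%. Then Q fell while Z rose, reaching 59.3% against 37.3% at 15 d, and 55.0% against 42.2% in Tuesday's at 20 d. The leak rate of 0.0140 /d carries 59.3% to 55.3%, beside the 55.0% found. In the birch run, 0.0228 /d carries 43.0% to 35.8% at 20 d, and that flask holds 36.1%.

The runs stem from a simulated flask for an exercise; the scatter is artificial.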